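The runs were computed for an exercise; scatter was added.

If the substrate peak of a run shrinks by the same fraction every hour, whatever the charge, one number holds the question: n, the time of reading multiplied by that fractional rate k, which counts how many times the substrate has fallen by a factor e.

| setting | zeta | beta | flask |
|---|---|---|---|
| substrate | 0.090 M | 0.36 M | 0.18 M |
| gas | 49 mM (held) | 49 mM (held) | 49 mM (held) |
| remark | run made earlier | run made earlier |  |
| time |  |  | 30 h |

| run | time / h | target / % | substrate / % |
|---|---|---|---|
| zeta | 5.00 | 31.2 | 68.0 |
| zeta | 10.0 | 54.9 | 45.2 |
| zeta | 15.0 | 71.5 | 28.5 |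
| zeta | 20.0 | 79.2 | 20.8 |
| zeta | 25.0 | 86.1 | 14.2 |
| zeta | 30.0 | 89.6 | 7.6 |
| zeta | 40.0 | 95.5 | 3.4 |
| beta | 5.00 | 33.6 | 67.8 |
| beta | 10.0 | 53.8 | 44.3 |
| beta | 15.0 | 68.3 | 30.0 |
| beta | 20.0 | 80.8 | 21.3 |
| beta | 25.0 | 86.6 | 13.7 |
| beta | 30.0 | 89.8 | 7.2 |
| beta | 40.0 | 95.4 | 4.7 |

(standard deviation of a reading: 1 percentage point)

* the target standing at 30 h, as a percentage of the substrate charged
* concentration of reagent in solution at 8.0 h, in percent of saturation
* the change that raises the amount of target at 30 h, in percent of the substrate charged most ("none" if none brings more than 2 percentage points) (south-west / north-west / none)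
* amount of target at 30 h, in percent of the substrate charged, after north-west

- what was read earlier has a scatter of 1 percentage point, one standard deviation
- at the start none of the gas is in solution
- reagent is what gas becomes in solution

- south-west: doubling the transfer coefficient of the gas, all else as stated
- north-west: doubling the saturation concentration of gas, all else as stated

At 20.0 h the zeta run has 20.8% substrate left and the beta run 21.3%, although the beta charge is larger by a factor of 4.00. I take their geometric mean, which gives k = 0.0779 h⁻¹, so for the flask at 30 h n = 2.34. In words, the flask reaches target 90.3%.

I test this on other readings: at 30.0 h the runs show target 89.6% and 89.8%, within the scatter of 1 percentage point. The gas is a harder test. The beta run needs reagent for its larger charge, yet its curve stays with the zeta curve, so at the held gas level the supply of reagent keeps up with that demand, and I expect no gain of 2 points from south-west. But both runs held gas at 49 mM, so they leave the effect of the saturation level untested. My answer of none therefore rests on an assumption of mine that n stays as it is after north-west, with target near 90.3%. But one number is not enough for the reagent, which no reading shows, so I give no figure for it.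

The forecast gives 90%, 100%, north-west and 99%, and on the gas it parts from me: “Doubling saturation should double the rate if the reaction is first order in reagent”.

The flask gives 90.5% of target and reagent at 86.1% of saturation at 8.0 h. The answer for the best change is none: south-west gains 0.049 points and north-west 0.13 points, below 2 points, leaving 90.7%.

    substrate ⇌ tight pair (K = 0.0160, k = 2.22 × 10⁻⁵ s⁻¹)
    tight pair ⇌ loose pair (K = 0.870, k = 0.00211 s⁻¹)
    reagent + tight pair → target (k = 28.5 M⁻¹ s⁻¹)
    reagent + loose pair → isomer of the product (k = 517 M⁻¹ s⁻¹)
    gas ⇌ reagent, rate k5*(csat - [reagent]) (kL = 3.31 × 10⁻⁴ s⁻¹)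
    substrate → decomposition product (k = 4.06 × 10⁻⁸ s⁻¹)

Carried to the same flask read at 20 h, n becomes 1.56, which gives target 79.0%, and that flask stands at 79.4%. In the flask at 5.61 h, tight pair goes to target 550 times as fast as it passes forward into loose pair. At 30.0 h the flask makes and uses tight pair at a ratio of 1.00, a steady-state intermediate, with 0% of it standing beside 0.216% of isomer of the product.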